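## The problem

The target 14 is the (R)-2-methylbutanoate of a lariciresinol-type lignan in the (2R,3S,4S) series. It has one oxolane ring (O1, C2 to C5) with a 4-hydroxy-3-methoxyphenyl group on C2, an acyloxymethyl arm on C3 and a 4-hydroxy-3-methoxybenzyl group on C4. Only one ring has to be closed, but C2, C3 and C4 are contiguous stereocentres arranged 2,3-trans and 3,4-cis, and a fourth stereocentre sits in the acyl group, which is best bought as the acid. The ring centres can be made to depend on one another: a C3 substituent that is still epimerisable settles trans to the C2 aryl group, and a C3 substituent next to an sp2 C4 shields one face of it. Hence only C2 needs absolute control, while the less stable 3,4-cis relation has to be set kinetically. The C2–O1 bond is a benzylic ether activated by a para oxygen, so it ionises under acid and is open to hydrogenolysis; the phenols must stay masked until the end; and the ester of an α-branched chiral acid would not survive hydride or strong base, so it goes on late. A short assembly is possible because O1–C5–C4 with the benzylic CH2 is the O–CH2–C≡CH chain of propargyl alcohol, C2–C3 with its aryl group and a carboxyl-level carbon on C3 is an arylidene malonate, and the arene of the benzyl arm is an aryl halide. Both arenes are the same guaiacyl unit, so the two aromatic pieces come from one family of cheap phenols.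

## Retrosynthesis

The last operation is a hydrogenation. The two aryl O–benzyl bonds of 14 and the two C–H bonds at C4 and at the benzylic carbon are cut, leading back to the (Z)-benzylidene ester 13 with both phenols as benzyl ethers. The neighbouring order, saturating and debenzylating first and acylating last, would leave one primary alcohol to be told apart from two phenols. With the ester already in place that problem does not arise, and the larger C3 arm shields its face of the alkene better than CH2OH would. The precursor has one ring stereocentre fewer. The forward step must add hydrogen to the face opposite the C3 arm and must spare the benzylic C2–O1 bond.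

The ester C–O bond of 13 is cut next, giving the primary alcohol 11 and (R)-2-methylbutanoic acid 12. Acylating only after all hydride and enolate chemistry keeps the α-centre of the acyl group out of harm, and 11 has a single free hydroxyl, so no selectivity is needed. The forward reaction must activate the acid without epimerising it.

The CH2OH group of 11 is taken back to the methyl ester 10, and 10 to the geminal diester 9 by adding a second ester at C3; in the forward sense the C3–CO2Me bond is broken. This removes C3 as a stereocentre and exposes a malonate. Carrying a single ester through the ring formation instead would make C3 stereogenic in the key step and take away the reversibility on which its selectivity rests. The forward dealkoxycarbonylation must protonate C3 and not the benzylic end of the dienolate, and the acidic C3–H should let the ester settle trans to the C2 aryl group. Methyl esters are chosen because chloride attacks methyl faster than ethyl, which allows a lower temperature.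

In 9 three bonds are cut at once: O1–C2, C3–C4 and the bond between the exocyclic CH and its aryl group. This gives the arylidene malonate 3, the aryl iodide 5 and propargyl alcohol 6. In the forward sense the alkoxide 7 of 6 adds to 3 to give the enolate 8, which zerovalent palladium and 5 close onto the alkyne. Cutting only C3–C4 (a preformed propargyl ether with a separate arylation), or attaching the aryl group later by a Heck-type reaction, would cost steps and would not fix the alkene geometry as anti carbopalladation does. The simplification is large: a trisubstituted ring with a stereocentre and a defined alkene becomes three achiral pieces, each zero or one step from purchased compounds. The forward reaction is asked for something not yet known, absolute control at C2 by the ligand on palladium; the 5-exo regiochemistry and the alkene geometry are intrinsic.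

The C=C bond of 3 is cut to O-benzylvanillin 1 and dimethyl malonate 2 (Knoevenagel), and the O–benzyl bond of 5 to 4-iodo-2-methoxyphenol 4. Benzyl is chosen for both phenols because it withstands alkoxide, hot chloride in DMSO and hydride, and leaves in the final hydrogenation at no cost in steps.

## Roads not taken

Alternative 1: The cut is at the C2–H bond and the O1–C5 bond, with C5 at the lactone oxidation level.
- **Key step:** the racemic keto diester 1-tert-butyl 4-methyl 2-[3-methoxy-4-(triisopropylsilyloxy)benzoyl]butanedioate A1 epimerises freely at the carbon between ketone and tert-butyl ester. RuCl(p-cymene)[(R,R)-TsDPEN] (divalent ruthenium) with HCO2H/Et3N would reduce it under dynamic kinetic resolution, and the new hydroxyl would lactonise onto the methyl ester to give the trans aryl paraconate A2.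
- **Merits:** transfer hydrogenation of α-substituted β-keto esters with dynamic resolution is established, uses a commercial catalyst and sets C2 and C3 together. In the reliability of its enantiocontrol this road is clearly better than the chosen one.
- **Weak points:** A2 lacks the benzyl group and carries C5 as a carbonyl. Alkylation of the lactone enolate at C4 goes anti to the C3 ester and gives the 3,4-trans relation, the opposite of what is needed, and the base also threatens C3. The lactone carbonyl must then be taken down to CH2 next to the acid-sensitive C2–O1 bond, through a lactol and Lewis acid/silane or through a diol and re-etherification; both put C2 at risk. Two carboxyl carbons also have to be told apart.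
- **Comparison:** the endgame would need six or more operations after A2. Against the better enantiocontrol, the chosen plan delivers the ring, both aryl groups and C5 at the right oxidation level in one step, reaches the 3,4-cis relation by hydrogenation, and needs about half the steps.

Alternative 2: The cut is at C2–C3 and C4–C5.
- **Key step:** CsF would release a carbonyl ylide from the α-chloro ether 1-(benzyloxy)-4-{chloro[(trimethylsilyl)methoxy]methyl}-2-methoxybenzene A4. The ylide would add across the C=C bond of (5R)-5-[(1R,2S,5R)-menthyloxy]furan-2(5H)-one A3, anti to the menthyloxy group, to give the cis-fused bicyclic lactone acetal A5.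
- **Merits:** the ring and C2, C3 and C4 come from one cycloaddition. The cis fusion guarantees the 3,4-cis relation, which the chosen plan must earn by facial selectivity in step 7, and the absolute configuration comes from a cheap menthol-derived auxiliary with a known facial preference. Both are real advantages.
- **Weak points:** the unsymmetrical ylide must orient so that its aryl-bearing carbon bonds to the α-carbon of the butenolide, and the aryl group must end up exo; neither is assured, and A4 is hydrolytically fragile. After A5 the acetal carbon must become ArCH2: unmasking, addition of an arylmetal, and removal of a benzylic hydroxyl in a molecule with a second, equally activated benzylic C–O bond (C2–O1). The lactone carbon must also be reduced to CH2OH.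
- **Comparison:** five or six further operations would follow A5. The chosen plan brings the second aryl group in at its final oxidation level during ring formation and needs no benzylic deoxygenation.

Alternative 3: The cut is at C3–C4.
- **Key step:** Cp2TiCl (trivalent titanium) would open the terminal epoxide of 2-[(S)-[4-(benzyloxy)-3-methoxyphenyl]{[(2E)-3-[4-(benzyloxy)-3-methoxyphenyl]prop-2-en-1-yl]oxy}methyl]oxirane A6 to a β-titanoxy radical at C3. This adds 5-exo-trig to the cinnamyl double bond, and the benzylic radical is reduced and protonated to give di-O-benzyl-(−)-lariciresinol A7.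
- **Merits:** A7 has the whole skeleton with the CH2OH free and is two steps from 14 (esterification with 12, hydrogenolysis). The radical cyclisation is known for this substrate class, and the absolute configuration would come from the single carbinol centre of A6, which established asymmetric methods can set. On precedent this road is stronger than the chosen one, and its endgame is as short.
- **Weak points:** the C3 and C4 centres are set by the conformational preference of a radical cyclisation, so mixtures at C4 are to be expected and would need chromatographic separation. More than two equivalents of Cp2TiCl are consumed. A6 is not trivial to make: an ionisation-prone benzylic epoxy alcohol must be O-allylated under base, where epoxide migration (Payne rearrangement) competes, and the sequence to A6 is linear.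
- **Comparison:** the chosen plan is convergent (three pieces, longest linear sequence six), uses the metal catalytically, and sets alkene geometry, C3 and C4 in separate steps that can each be corrected. It cannot match the certainty of enantiocontrol; for that it relies on a resolution fallback.

Key step: step 3

Assumption: 4-(benzyloxy)-3-methoxybenzaldehyde, 4-iodo-2-methoxyphenol and (R)-2-methylbutanoic acid are taken as purchasable. The sense of induction in step 3 cannot be predicted, so the enantiomer of DTBM-SEGPHOS that proves to favour the (2S) diester is meant.

Step 1
Reactants: 1 4-(benzyloxy)-3-methoxybenzaldehyde (O-benzylvanillin); 2 dimethyl malonate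
Product: 3 dimethyl 2-{[4-(benzyloxy)-3-methoxyphenyl]methylidene}propanedioate
Conditions: piperidine (cat.), AcOH (cat.), toluene, reflux, Dean–Stark
Reagents that add atoms: none
Why: Knoevenagel condensation of a non-enolisable aldehyde with a malonate under piperidinium acetate catalysis, driven by azeotropic removal of water; the symmetric malonate leaves no alkene geometry to control.

Step 2
Reactants: 4 4-iodo-2-methoxyphenol
Product: 5 1-(benzyloxy)-4-iodo-2-methoxybenzene
Conditions: BnBr, K2CO3, DMF, 25 °C
Reagents that add atoms: benzyl bromide, BrCc1ccccc1
Why: Williamson ether synthesis; the phenoxide is alkylated on oxygen by the benzylic bromide and the aryl iodide is inert to these conditions.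

Step 3
Reactants: 6 propargyl alcohol (prop-2-yn-1-ol); 3 dimethyl 2-{[4-(benzyloxy)-3-methoxyphenyl]methylidene}propanedioate; 5 1-(benzyloxy)-4-iodo-2-methoxybenzene
Product: 9 dimethyl (2S,4Z)-2-[4-(benzyloxy)-3-methoxyphenyl]-4-{[4-(benzyloxy)-3-methoxyphenyl]methylidene}oxolane-3,3-dicarboxylate, via sodium prop-2-yn-1-olate 7 (not isolated), via sodium enolate of the oxa-Michael adduct 8 (not isolated)
Conditions: 6, NaH, THF, 0 °C; then 3, 5, Pd2(dba)3 (2.5 mol%), DTBM-SEGPHOS (6 mol%, antipode chosen to give (2S)-9), THF/DMSO, 25 °C
Reagents that add atoms: none
Why: Proposed new method: the closest known reaction type is the racemic palladium-mediated three-component coupling of a propargyl alkoxide, an alkylidene malonate and an aryl halide, and what is new is control of C2 by a chiral ligand. Alkoxide 7 adds reversibly to 3 (oxa-Michael, O1–C2) to give enolate 8 as a pair of rapidly interconverting enantiomers, while 5 adds oxidatively to zerovalent palladium to give an arylpalladium iodide carrying the bisphosphine. After loss of iodide this divalent palladium aryl binds the alkyne of 8, the malonate carbon attacks the triple bond from the side opposite the metal in a 5-exo-dig closure (C3–C4), and reductive elimination from the vinyl(aryl)palladium joins the aryl group to the exocyclic carbon and returns zerovalent palladium. The anti addition places the incoming aryl group trans to C3, so the Z alkene follows from the mechanism and needs no further control. C2, the only new stereocentre, is fixed in the ring closure: since the retro-oxa-Michael reaction equilibrates the enantiomers of 8 faster than either cyclises, the chiral pocket of DTBM-SEGPHOS should let one of them close faster, with its C2 aryl group in the pseudo-equatorial position of the forming envelope that clashes least with the ligand aryl groups (a dynamic kinetic ring closure). The selectivity required is thus between two diastereomeric transition states, and the substrate helps through the large aryl group next to the nucleophilic carbon and through the geminal diester, which keeps C3 achiral, makes the first addition reversible and renders the product configurationally stable once C3 is quaternary. Enantioselective arylative anti additions of tethered nucleophiles to alkynes on bisphosphine-ligated divalent palladium support the idea, but the sense of induction cannot be predicted and the ligand antipode is chosen accordingly. Copper is left out so that Sonogashira coupling of the terminal alkyne does not compete.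

Step 4
Reactants: 9 dimethyl (2S,4Z)-2-[4-(benzyloxy)-3-methoxyphenyl]-4-{[4-(benzyloxy)-3-methoxyphenyl]methylidene}oxolane-3,3-dicarboxylate
Product: 10 methyl (2R,3R,4Z)-2-[4-(benzyloxy)-3-methoxyphenyl]-4-{[4-(benzyloxy)-3-methoxyphenyl]methylidene}oxolane-3-carboxylate
Conditions: LiCl, H2O, DMSO, 140 °C
Reagents that add atoms: none
Why: Krapcho dealkoxycarbonylation: chloride removes a methyl group by SN2, the carboxylate loses CO2 and the ester enolate is protonated by water at C3, the α-carbon of the dienolate. The C3–H stays acidic under the conditions, so the ester should settle trans to the C2 aryl group (the less crowded 2,3-trans oxolane), while C2 itself is not involved.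

Step 5
Reactants: 10 methyl (2R,3R,4Z)-2-[4-(benzyloxy)-3-methoxyphenyl]-4-{[4-(benzyloxy)-3-methoxyphenyl]methylidene}oxolane-3-carboxylate
Product: 11 [(2R,3S,4Z)-2-[4-(benzyloxy)-3-methoxyphenyl]-4-{[4-(benzyloxy)-3-methoxyphenyl]methylidene}oxolan-3-yl]methanol
Conditions: LiAlH4, THF, 0 °C
Reagents that add atoms: none
Why: Hydride reduction of the ester to the primary alcohol; the unconjugated alkene and the benzyl ethers are inert to LiAlH4, and the low temperature keeps reduction faster than deprotonation at C3.

Step 6
Reactants: 11 [(2R,3S,4Z)-2-[4-(benzyloxy)-3-methoxyphenyl]-4-{[4-(benzyloxy)-3-methoxyphenyl]methylidene}oxolan-3-yl]methanol; 12 (R)-2-methylbutanoic acid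
Product: 13 [(2R,3S,4Z)-2-[4-(benzyloxy)-3-methoxyphenyl]-4-{[4-(benzyloxy)-3-methoxyphenyl]methylidene}oxolan-3-yl]methyl (2R)-2-methylbutanoate
Conditions: DCC, DMAP (cat.), CH2Cl2, 0 °C to 25 °C
Reagents that add atoms: none
Why: Steglich esterification; the only free hydroxyl is the primary one, and carbodiimide activation with catalytic DMAP at low temperature is mild enough to leave the α-centre of the acid intact.

Step 7
Reactants: 13 [(2R,3S,4Z)-2-[4-(benzyloxy)-3-methoxyphenyl]-4-{[4-(benzyloxy)-3-methoxyphenyl]methylidene}oxolan-3-yl]methyl (2R)-2-methylbutanoate
Product: 14 [(2R,3S,4S)-2-(4-hydroxy-3-methoxyphenyl)-4-[(4-hydroxy-3-methoxyphenyl)methyl]oxolan-3-yl]methyl (2R)-2-methylbutanoate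
Conditions: H2 (1 atm), 10% Pd/C, EtOAc/EtOH, 25 °C
Reagents that add atoms: none
Why: Heterogeneous catalytic hydrogenation with hydrogenolysis of the two aryl benzyl ethers. Hydrogen should add syn to the exocyclic alkene from the ring face opposite the adjacent C3 acyloxymethyl arm, which puts the new benzyl group cis to that arm and sets C4 as (S); neutral solvent and one atmosphere are chosen so that the benzylic C2–O1 bond, slower to cleave than aryl benzyl ethers, is kept.

## Compound list

1 | 4-(benzyloxy)-3-methoxybenzaldehyde (O-benzylvanillin) | O=Cc1ccc(OCc2ccccc2)c(OC)c1 | starting material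
2 | dimethyl malonate | COC(=O)CC(=O)OC | starting material
3 | dimethyl 2-{[4-(benzyloxy)-3-methoxyphenyl]methylidene}propanedioate | COC(=O)C(=Cc1ccc(OCc2ccccc2)c(OC)c1)C(=O)OC | intermediate
4 | 4-iodo-2-methoxyphenol | Oc1ccc(I)cc1OC | starting material
5 | 1-(benzyloxy)-4-iodo-2-methoxybenzene | COc1cc(I)ccc1OCc1ccccc1 | intermediate
6 | propargyl alcohol (prop-2-yn-1-ol) | C#CCO | starting material
7 | sodium prop-2-yn-1-olate | [Na+].[O-]CC#C | intermediate
8 | sodium enolate of dimethyl 2-{[4-(benzyloxy)-3-methoxyphenyl](prop-2-yn-1-yloxy)methyl}propanedioate (racemic, enantiomers interconverting) | COC(=O)C(C(OCC#C)c1ccc(OCc2ccccc2)c(OC)c1)=C([O-])OC.[Na+] | intermediate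
9 | dimethyl (2S,4Z)-2-[4-(benzyloxy)-3-methoxyphenyl]-4-{[4-(benzyloxy)-3-methoxyphenyl]methylidene}oxolane-3,3-dicarboxylate | COC(=O)C1(C(=O)OC)/C(=C/c2ccc(OCc3ccccc3)c(OC)c2)CO[C@H]1c4ccc(OCc5ccccc5)c(OC)c4 | intermediate
10 | methyl (2R,3R,4Z)-2-[4-(benzyloxy)-3-methoxyphenyl]-4-{[4-(benzyloxy)-3-methoxyphenyl]methylidene}oxolane-3-carboxylate (2,3-trans) | COC(=O)[C@@H]1/C(=C/c2ccc(OCc3ccccc3)c(OC)c2)CO[C@H]1c4ccc(OCc5ccccc5)c(OC)c4 | intermediate
11 | [(2R,3S,4Z)-2-[4-(benzyloxy)-3-methoxyphenyl]-4-{[4-(benzyloxy)-3-methoxyphenyl]methylidene}oxolan-3-yl]methanol | OC[C@@H]1/C(=C/c2ccc(OCc3ccccc3)c(OC)c2)CO[C@H]1c4ccc(OCc5ccccc5)c(OC)c4 | intermediate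
12 | (R)-2-methylbutanoic acid | CC[C@@H](C)C(=O)O | starting material
13 | [(2R,3S,4Z)-2-[4-(benzyloxy)-3-methoxyphenyl]-4-{[4-(benzyloxy)-3-methoxyphenyl]methylidene}oxolan-3-yl]methyl (2R)-2-methylbutanoate | CC[C@@H](C)C(=O)OC[C@@H]1/C(=C/c2ccc(OCc3ccccc3)c(OC)c2)CO[C@H]1c4ccc(OCc5ccccc5)c(OC)c4 | intermediate
14 | [(2R,3S,4S)-2-(4-hydroxy-3-methoxyphenyl)-4-[(4-hydroxy-3-methoxyphenyl)methyl]oxolan-3-yl]methyl (2R)-2-methylbutanoate | CC[C@@H](C)C(=O)OC[C@@H]1[C@H](Cc2ccc(O)c(OC)c2)CO[C@H]1c1ccc(O)c(OC)c1 | target

## Step count and risks

Total step count: 7. Longest linear sequence: 6 (steps 1, 3, 4, 5, 6, 7).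

Step 3 (key step, proposed new method). The most likely failure is insufficient discrimination between the two enantiomers of 8 in the ring closure, because the ligand sits on the alkyne face remote from C2 and the centre being selected lies several atoms from the metal. A chelating bisphosphine may also slow alkyne binding, so that direct arylation of the alkyne or simple return of 8 to 3 gains ground.
Fallback (known chemistry), setting out from 3, 5 and 6 and returning at 11: the coupling is run in its established racemic form with alkoxide 7 and triphenylphosphine-ligated zerovalent palladium (PdCl2(PPh3)2 reduced in the flask with n-BuLi, THF/DMSO). This should give racemic dimethyl (4Z)-2-[4-(benzyloxy)-3-methoxyphenyl]-4-{[4-(benzyloxy)-3-methoxyphenyl]methylidene}oxolane-3,3-dicarboxylate F1. Saponification of both esters (KOH, aqueous MeOH, reflux; then HCl) should give the racemic oxolane-3,3-dicarboxylic acid F2; because C3 is quaternary, no enolate can form during hydrolysis. Warming in toluene should expel CO2 and give mainly the racemic 2,3-trans oxolane-3-carboxylic acid F3. Crystallisation with the enantiomer of 1-phenylethylamine whose salt with the (2R,3R) acid is the less soluble one should give the 1-phenylethylammonium (2R,3R,4Z)-carboxylate salt F4; a minor cis acid would stay in the mother liquor. Dilute HCl then releases the (2R,3R,4Z)-oxolane-3-carboxylic acid F5, and LiAlH4 in THF reduces it to alcohol 11. The same crystallisation can also raise a partial enantiomeric excess from step 3.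

Step 4. The most likely failure is migration of the double bond into conjugation with the ester, by protonation of the dienolate at the benzylic end or by later equilibration at 140 °C. A second failure mode is erosion of the C2 configuration through reversible ring-opening β-elimination of the C3 enolate.
Fallback, setting out from 9 and returning at 10: one ester is hydrolysed selectively (KOH, 1 equiv., THF/H2O, 0 °C; then acid) to (2S,4Z)-2-[4-(benzyloxy)-3-methoxyphenyl]-4-{[4-(benzyloxy)-3-methoxyphenyl]methylidene}-3-(methoxycarbonyl)oxolane-3-carboxylic acid F6, obtained as both C3 epimers. This malonic half-acid is decarboxylated under neutral conditions (toluene, 100 °C, or catalytic Cu2O in MeCN, 80 °C) through the enol, without chloride, strong base or a free enolate, to give 10.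

Step 7. The most likely failure is poor facial selectivity, since the C2 aryl group on the lower face opposes the shielding by the C3 arm. Palladium-hydride-mediated shift of the alkene into the ring would lose the C3 configuration, and over-reduction would cleave the C2–O1 bond.
Fallback, setting out from 13 and returning at 14: alkene saturation is separated from deprotection. Hydrogen-atom-transfer hydrogenation (catalytic Mn(dpm)3 (trivalent manganese), PhSiH3, t-BuOOH, i-PrOH, 25 °C) should deliver hydrogen to C4 from a bulky metal hydride on the face opposite the C3 arm and leave benzyl ethers and the ring ether untouched. It should give [(2R,3S,4S)-2-[4-(benzyloxy)-3-methoxyphenyl]-4-{[4-(benzyloxy)-3-methoxyphenyl]methyl}oxolan-3-yl]methyl (2R)-2-methylbutanoate F7, which can be freed of any C4 epimer by chromatography. Debenzylation (H2, Pd/C, EtOAc, short contact) then gives 14 as a pure deprotection.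

Step 6. The most likely failure is partial epimerisation of the α-centre of the acyl donor while the acid is activated (acylpyridinium or ketene pathway), or diversion of the branched acid to the N-acylurea.
Fallback, setting out from 11 and 12 and returning at 13: Mitsunobu esterification (PPh3, DIAD, THF, 0 °C) activates the primary alcohol instead of the acid, so 12 enters as a carboxylate nucleophile and its α-centre is never acidified. No new compound is involved.

## Further compounds

F1 | step 3 | racemic dimethyl (4Z)-2-[4-(benzyloxy)-3-methoxyphenyl]-4-{[4-(benzyloxy)-3-methoxyphenyl]methylidene}oxolane-3,3-dicarboxylate | COC(=O)C1(C(=O)OC)/C(=C/c2ccc(OCc3ccccc3)c(OC)c2)COC1c4ccc(OCc5ccccc5)c(OC)c4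
F2 | step 3 | racemic (4Z)-2-[4-(benzyloxy)-3-methoxyphenyl]-4-{[4-(benzyloxy)-3-methoxyphenyl]methylidene}oxolane-3,3-dicarboxylic acid | OC(=O)C1(C(=O)O)/C(=C/c2ccc(OCc3ccccc3)c(OC)c2)COC1c4ccc(OCc5ccccc5)c(OC)c4
F3 | step 3 | racemic 2,3-trans (4Z)-2-[4-(benzyloxy)-3-methoxyphenyl]-4-{[4-(benzyloxy)-3-methoxyphenyl]methylidene}oxolane-3-carboxylic acid | OC(=O)C1/C(=C/c2ccc(OCc3ccccc3)c(OC)c2)COC1c4ccc(OCc5ccccc5)c(OC)c4
F4 | step 3 | 1-phenylethylammonium (2R,3R,4Z)-2-[4-(benzyloxy)-3-methoxyphenyl]-4-{[4-(benzyloxy)-3-methoxyphenyl]methylidene}oxolane-3-carboxylate (one enantiomer of the amine, whose configuration the SMILES omits) | [O-]C(=O)[C@@H]1/C(=C/c2ccc(OCc3ccccc3)c(OC)c2)CO[C@H]1c4ccc(OCc5ccccc5)c(OC)c4.CC([NH3+])c1ccccc1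
F5 | step 3 | (2R,3R,4Z)-2-[4-(benzyloxy)-3-methoxyphenyl]-4-{[4-(benzyloxy)-3-methoxyphenyl]methylidene}oxolane-3-carboxylic acid | OC(=O)[C@@H]1/C(=C/c2ccc(OCc3ccccc3)c(OC)c2)CO[C@H]1c4ccc(OCc5ccccc5)c(OC)c4
F6 | step 4 | (2S,4Z)-2-[4-(benzyloxy)-3-methoxyphenyl]-4-{[4-(benzyloxy)-3-methoxyphenyl]methylidene}-3-(methoxycarbonyl)oxolane-3-carboxylic acid (both C3 epimers) | OC(=O)C1(C(=O)OC)/C(=C/c2ccc(OCc3ccccc3)c(OC)c2)CO[C@H]1c4ccc(OCc5ccccc5)c(OC)c4
F0 | step 6 | none | none
F7 | step 7 | [(2R,3S,4S)-2-[4-(benzyloxy)-3-methoxyphenyl]-4-{[4-(benzyloxy)-3-methoxyphenyl]methyl}oxolan-3-yl]methyl (2R)-2-methylbutanoate | CC[C@@H](C)C(=O)OC[C@@H]1[C@H](Cc2ccc(OCc3ccccc3)c(OC)c2)CO[C@H]1c4ccc(OCc5ccccc5)c(OC)c4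
A1 | alternative 1 | racemic 1-tert-butyl 4-methyl 2-[3-methoxy-4-(triisopropylsilyloxy)benzoyl]butanedioate | COC(=O)CC(C(=O)OC(C)(C)C)C(=O)c1ccc(O[Si](C(C)C)(C(C)C)C(C)C)c(OC)c1
A2 | alternative 1 | tert-butyl (2R,3R)-2-[3-methoxy-4-(triisopropylsilyloxy)phenyl]-5-oxooxolane-3-carboxylate (trans aryl paraconate) | CC(C)(C)OC(=O)[C@@H]1CC(=O)O[C@H]1c1ccc(O[Si](C(C)C)(C(C)C)C(C)C)c(OC)c1
A3 | alternative 2 | (5R)-5-[(1R,2S,5R)-menthyloxy]furan-2(5H)-one | O1C(=O)C=C[C@@H]1O[C@@H]2C[C@H](C)CC[C@H]2C(C)C
A4 | alternative 2 | racemic 1-(benzyloxy)-4-{chloro[(trimethylsilyl)methoxy]methyl}-2-methoxybenzene | ClC(OC[Si](C)(C)C)c1ccc(OCc2ccccc2)c(OC)c1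
A5 | alternative 2 | cis-fused 6-[4-(benzyloxy)-3-methoxyphenyl]-4-[(1R,2S,5R)-menthyloxy]-3,7-dioxabicyclo[3.3.0]octan-2-one | O1C(=O)[C@@H]2[C@H]([C@@H]1O[C@@H]3C[C@H](C)CC[C@H]3C(C)C)CO[C@H]2c4ccc(OCc5ccccc5)c(OC)c4
A6 | alternative 3 | 2-[(S)-[4-(benzyloxy)-3-methoxyphenyl]{[(2E)-3-[4-(benzyloxy)-3-methoxyphenyl]prop-2-en-1-yl]oxy}methyl]oxirane (either epimer at the oxirane carbon) | C(/C=C/c1ccc(OCc2ccccc2)c(OC)c1)O[C@H](C3CO3)c4ccc(OCc5ccccc5)c(OC)c4
A7 | alternative 3 | [(2R,3S,4S)-2-[4-(benzyloxy)-3-methoxyphenyl]-4-{[4-(benzyloxy)-3-methoxyphenyl]methyl}oxolan-3-yl]methanol (di-O-benzyl-(−)-lariciresinol) | OC[C@@H]1[C@H](Cc2ccc(OCc3ccccc3)c(OC)c2)CO[C@H]1c4ccc(OCc5ccccc5)c(OC)c4
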